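## Structural features

The target is a depside with two benzene rings, one unbranched heptyl chain and no stereocentre. Ring A is a benzoic acid with the heptyl group at C2, an acyloxy group at C4 and a free hydroxyl at C6. Ring B is a 2,4-dihydroxy-6-methylbenzoyl unit bound through its carbonyl carbon to O4 of ring A. This aryl ester is the only link between the rings and is an activated phenolic ester, so hydroxide, alkoxides and amines would cleave it or shift the acyl group to a free phenol. The carboxylic acid of ring A lies between an alkyl group and a hydroxyl on an electron-rich ring and tends to lose CO2 on heating or in strong acid. The difficulty is threefold: building the 1,2,4,6-substituted ring A with the right neighbours, telling O4 from O6 so that only O4 is acylated, and unmasking everything without harming the depside ester or the acid. Ring B needs no construction, since it is orsellinic acid. The key step uses the fact that C1 and C2 of ring A (carboxyl, heptyl) are the two sp carbons of a dec-2-ynoate and C3–C6 (H, O, H, O) are a four-carbon diene oxygenated at its 1- and 3-positions; a cycloaddition forms C1–C6 and C2–C3 and leaves O4 free and O6 as a methyl ether.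

## Logic of the disconnections

**21 from 20.** The O–CH2Ph bond of the ring A ester is cut last. The free acid is the most fragile function and is best released under neutral conditions at room temperature. The cut removes nothing from the skeleton but lets all earlier chemistry run on an ester. The forward step must leave the aryl ester and the arenes untouched, which hydrogenolysis over palladium does.

**20 from 19.** The O–CH3 bond at C6 of ring A and the two O–CH2Ph bonds of ring B are cut. 19 has no free hydroxyl and is a stable coupling product. The methyl ether sits beside the ester carbonyl, so a boron Lewis acid can remove it by chelation, and the same reagent takes the aryl benzyl ethers. The forward step must spare the depside ester and must intercept the benzyl cations it releases.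

**19 from 14 and 17 (through 18).** The C(=O)–O bond of the depside is cut. This divides the molecule into two halves of similar size, and the ring B half comes from a purchasable acid. The forward step needs 14 to carry one free hydroxyl only, at C4, and needs strong activation of an acyl donor that has two ortho substituents.

**17 from 16 from 15.** The two aryl O–benzyl bonds are cut, and the benzyl ester formed alongside them is hydrolysed again. The phenols of ring B must be masked before an acid chloride can be made. The demand is exhaustive benzylation followed by hydrolysis of a hindered ester without loss of the ethers.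

**14 from 4 and 11.** The C1–C6 and C2–C3 bonds of ring A are cut. A benzene ring with four different substituents is reduced to a linear alkynoate and a four-carbon diene, and the O4/O6 distinction comes with the ring. The forward step must give one regioisomer and must aromatise by loss of methanol before water reaches the ketal. The partners are chosen for the endgame: a benzyl ester on the ynoate, a dimethyl ketene acetal that leaves O6 methylated, and a trimethylsilyl group at O4 that falls off in the work-up.

**4 from 1 and 2.** The C(sp)–C(=O) bond is cut. A terminal alkyne and a chloroformate are both purchasable, and the benzyl ester is installed in the same operation. The demand is clean mono-acylation of the acetylide.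

**11 from 9, 9 from 8, 8 from 5 and 6.** The O–Si bond, the two C–OMe bonds and the C–C bond between the acetyl carbon and the vinylidene carbon are cut in turn. Each cut removes one functional group and ends at two bulk chemicals. The demands are a kinetic enolate that is trapped on oxygen and a non-aqueous isolation of the diene.

## Other disconnections considered

**Alternative 1:** The cut removes the aryl–C(=O) bond of ring B and the C(=O)–O4 bond together; the carbonyl carbon comes from carbon monoxide A4. In the forward step 1,5-bis(benzyloxy)-2-iodo-3-methylbenzene A2 adds oxidatively to zerovalent palladium (from Pd(OAc)2 and Xantphos). A4 inserts to give an aroyl complex of divalent palladium, and the C4 phenoxide of benzyl 2-heptyl-4,6-dihydroxybenzoate A3 attacks it. The product is benzyl 4-{[2,4-bis(benzyloxy)-6-methylbenzoyl]oxy}-2-heptyl-6-hydroxybenzoate A1.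
- In favour: no acid chloride and no ester hydrolysis on the ring B side. A1 has O6 free, so one hydrogenolysis finishes the synthesis and no methyl ether has to be cleaved. On the endgame this alternative is the better of the two, by one step and by avoiding a Lewis acid.
- Against: it makes the depside bond, not ring A, so A3 must still be built by some ring synthesis. The iodide lies between a methyl and a benzyloxy group, and phenoxides are weak nucleophiles toward aroylpalladium species, so reduction of the iodide or direct C–O coupling may compete. Site selectivity between the two phenols of A3 rests only on the hydrogen bond of O6, and A4 is a toxic gas.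
- Comparison: the chosen acylation is a plain addition–elimination on a phenol with one free hydroxyl, so it has no selectivity question. Overall step count depends on how A3 is reached and is expected to be about equal.

**Alternative 2:** The cut opens the C1–C2 bond of ring A and unfolds the ring into 3,5,7-trioxotetradecanoic acid A6. In the forward step, in buffered water near neutrality, the enol of chain C2 adds to the C7 ketone; dehydration and enolisation give 2-heptyl-4,6-dihydroxybenzoic acid A5.
- In favour: it follows the biosynthetic folding, uses no protecting group, and forms the ring in one operation from one chain. For ring A alone it is the equal of the chosen plan or shorter.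
- Against: A6 is a β-keto acid and loses CO2 easily. Its triketone can also close by Claisen condensation onto the carboxyl carbon or lactonise to 4-hydroxy-6-(2-oxononyl)-2H-pyran-2-one A7, and nothing but the medium directs the mode of closure without an enzyme. A5 has both phenols and the acid free and is itself prone to decarboxylation, so it would need esterification and a selective acylation before the depside can be made.
- Comparison: the chosen cycloaddition fixes the regiochemistry through the polarity of its partners and delivers the ester and the O4/O6 distinction in the same step. The steps that Alternative 2 saves in ring formation are spent again on protection.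

**Alternative 3:** The cut removes four bonds of ring A. In the forward step, irradiation of benzyl 2-diazo-4-methylidene-3-oxoundecanoate A9 causes a Wolff rearrangement, whose alkenyl shift forms C1–C2, and gives the vinylketene benzyl 3-methylidene-2-(oxomethylidene)decanoate A11. A11 adds ethoxyethyne A10 in a (2+2) step that forms C1–C6 and C4–C5. The cyclobutenone opens in a four-electron process and closes again in a six-electron process that forms C3–C4; tautomerisation gives benzyl 6-ethoxy-2-heptyl-4-hydroxybenzoate A8.
- In favour: A8 has the substitution pattern of 14, with O4 free and O6 as an ether. On regiochemical outcome and oxygen differentiation it is the equal of the chosen plan, and the polarity of the ynol ether leaves no doubt about orientation.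
- Against: A9 needs several steps, and its α-methylene β-keto ester unit is a strong Michael acceptor that may oligomerise. A diazo compound and a photochemical step limit scale. A11 is also an acylketene and may react with A10 as an oxadiene in a (4+2) sense. A10 is volatile and costly, and an ethyl ether at O6 is expected to be cleaved more slowly than a methyl ether.
- Comparison: a four-stage pericyclic cascade stands against one cycloaddition with elimination. The precursors of the chosen plan take one and three steps from bulk chemicals, which is shorter, and the endgame after the ring is formed would be the same.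

Key step: step 5

Remark on the chemistry: BCl3 cannot be expected to spare aryl benzyl ethers while it cleaves a chelated aryl methyl ether, so step 9 is planned to remove the methyl ether and both benzyl ethers of ring B together; only the benzyl ester is left for hydrogenolysis.

## Route

Step 1
Reactants: 1 non-1-yne; 2 benzyl chloroformate
Product: 4 benzyl dec-2-ynoate, via lithium non-1-ynide 3 (not isolated)
Conditions: n-BuLi, THF, −78 °C; then 2, −78 °C → 0 °C
Reagents that add atoms: none
Why: n-BuLi deprotonates the terminal alkyne, and C-acylation of the lithium acetylide with a chloroformate is the standard alkynoate synthesis; low temperature and addition of the acetylide to the chloroformate prevent a second addition.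

Step 2
Reactants: 5 acetyl chloride; 6 1,1-dichloroethene
Product: 8 4,4-dichlorobut-3-en-2-one, via 4,4,4-trichlorobutan-2-one 7 (not isolated)
Conditions: AlCl3, CH2Cl2, 0 °C → rt; ice/dil. HCl; distillation under reduced pressure (−HCl)
Reagents that add atoms: none
Why: Friedel–Crafts-type acylation of the alkene at its CH2 carbon gives the β-trichloromethyl ketone, which loses HCl by β-elimination to the conjugated dichloroenone.

Step 3
Reactants: 8 4,4-dichlorobut-3-en-2-one
Product: 9 4,4-dimethoxybut-3-en-2-one
Conditions: NaOMe (2.1 equiv), MeOH, 0 °C → rt
Reagents that add atoms: sodium methoxide, C[O-].[Na+]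
Why: Two successive addition–elimination substitutions at the β-carbon of the enone (a vinylogous acid chloride) replace both chlorides by methoxide.

Step 4
Reactants: 9 4,4-dimethoxybut-3-en-2-one
Product: 11 1,1-dimethoxy-3-(trimethylsilyloxy)buta-1,3-diene, via lithium 4,4-dimethoxybuta-1,3-dien-2-olate 10 (not isolated)
Conditions: LiN(i-Pr)2 (LDA), THF, −78 °C; Me3SiCl, −78 °C → rt; pentane, filtration under N2, distillation in vacuo
Reagents that add atoms: chlorotrimethylsilane, C[Si](C)(C)Cl
Why: The methyl group is the only enolisable position, so kinetic deprotonation and O-silylation of the enolate give the 2-silyloxydiene; the work-up is kept free of water because the diene is both a ketene acetal and a silyl enol ether.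

Step 5
Reactants: 4 benzyl dec-2-ynoate; 11 1,1-dimethoxy-3-(trimethylsilyloxy)buta-1,3-diene
Product: 14 benzyl 2-heptyl-4-hydroxy-6-methoxybenzoate, via cyclohexa-1,4-diene cycloadduct 12 (not isolated), via aryl trimethylsilyl ether 13 (not isolated)
Conditions: 11 (2–3 equiv, in two portions), xylene, 130 °C, sealed tube; then 0.5 M HCl, THF, rt
Reagents that add atoms: none
Why: This is a Diels–Alder cycloaddition of normal electron demand: three oxygen donors raise the diene HOMO and place its largest coefficient on the CH2 terminus, while the ynoate LUMO is largest at the β-carbon, so the CH2–Cβ bond (C2–C3 of ring A) leads and the ketene-acetal carbon closes on Cα (C1–C6). The closest known reaction type is the benzannulation of alk-2-ynoates with 1,1-dialkoxy-3-silyloxybuta-1,3-dienes to 2-alkyl-6-alkoxy-4-hydroxybenzoates. The six-membered ring is closed in one suprafacial (4+2) event, which may be strongly asynchronous and Michael-like without a change in outcome. Adduct 12 has a ketal at C6 and a CH2 at C3; 1,4-elimination of methanol across these positions gives arene 13, driven by aromatisation, and dilute acid then cleaves the Si–O bond to the phenol. No stereocentre is formed. The only selectivity needed is regiochemical (heptyl beside a ring CH, ester beside the methoxy group), and the matched polarisation secures it, since the reverse orientation would pair two electron-rich or two electron-poor termini. Methanol must be lost before water is admitted, because hydrolysis of the ketal in 12 would lead to a C6 ketone and erase the O4/O6 difference; aromatisation is therefore completed thermally before the acid is added. The benzyl ester and the alkyl chain should be inert at this temperature.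

Step 6
Reactants: 15 orsellinic acid (2,4-dihydroxy-6-methylbenzoic acid)
Product: 16 benzyl 2,4-bis(benzyloxy)-6-methylbenzoate
Conditions: BnBr (3.5 equiv), K2CO3, DMF, rt → 50 °C
Reagents that add atoms: benzyl bromide, BrCc1ccccc1
Why: Williamson alkylation; the carboxylate reacts first, which also blocks decarboxylation, and the two phenoxides follow, the hydrogen-bonded one on gentle warming.

Step 7
Reactants: 16 benzyl 2,4-bis(benzyloxy)-6-methylbenzoate
Product: 17 2,4-bis(benzyloxy)-6-methylbenzoic acid
Conditions: KOH, DMSO/H2O, 90 °C; then cold 1 M HCl to pH 2–3
Reagents that add atoms: potassium hydroxide, [K+].[OH-]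
Why: Saponification of a hindered benzoate with poorly solvated hydroxide; aryl benzyl ethers are inert to base, and attack at the carbonyl or at the benzylic carbon leads to the same acid.

Step 8
Reactants: 17 2,4-bis(benzyloxy)-6-methylbenzoic acid; 14 benzyl 2-heptyl-4-hydroxy-6-methoxybenzoate
Product: 19 benzyl 4-{[2,4-bis(benzyloxy)-6-methylbenzoyl]oxy}-2-heptyl-6-methoxybenzoate, via aroyl chloride 18 (not isolated)
Conditions: 17 (1.2 equiv), (COCl)2, DMF (cat.), CH2Cl2, 0 °C → rt, evaporate; then 14, Et3N, DMAP (cat.), CH2Cl2, 0 °C → rt
Reagents that add atoms: none
Why: Vilsmeier-type activation gives the acid chloride, and DMAP-catalysed acylation takes place at the only free hydroxyl of 14, an unhindered phenol made more acidic by the para ester; nucleophilic catalysis compensates for the two ortho substituents of the acyl donor.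

Step 9
Reactants: 19 benzyl 4-{[2,4-bis(benzyloxy)-6-methylbenzoyl]oxy}-2-heptyl-6-methoxybenzoate
Product: 20 benzyl 4-[(2,4-dihydroxy-6-methylbenzoyl)oxy]-2-heptyl-6-hydroxybenzoate
Conditions: BCl3 (1 M in CH2Cl2, 6 equiv), C6HMe5 (5 equiv), CH2Cl2, −78 °C → 0 °C; MeOH at −78 °C, then water
Reagents that add atoms: none
Why: Lewis-acid ether cleavage: boron bridges the ring A ester carbonyl and the C6 methoxy oxygen and chloride removes the methyl group, while the aryl benzyl ethers of ring B ionise and pentamethylbenzene traps the benzyl cations by Friedel–Crafts alkylation before they reach the phenolic rings. The benzyl ester, flanked by two ortho substituents, is expected to be the slowest group; any of it that is cleaved gives 21 itself and is carried through step 10.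

Step 10
Reactants: 20 benzyl 4-[(2,4-dihydroxy-6-methylbenzoyl)oxy]-2-heptyl-6-hydroxybenzoate
Product: 21 4-[(2,4-dihydroxy-6-methylbenzoyl)oxy]-2-heptyl-6-hydroxybenzoic acid
Conditions: H2 (1 atm), 10% Pd/C, EtOAc, rt; filtration, evaporation below 30 °C
Reagents that add atoms: none
Why: Hydrogenolysis of the benzylic C–O bond is neutral and runs at room temperature, so the aryl ester is not cleaved and the acid is not decarboxylated; any benzyl ether that survived step 9 is removed here as well.

## Compound list

1 | non-1-yne | CCCCCCCC#C | starting material
2 | benzyl chloroformate | O=C(Cl)OCc1ccccc1 | starting material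
3 | lithium non-1-ynide | [Li]C#CCCCCCCC | intermediate (not isolated)
4 | benzyl dec-2-ynoate | CCCCCCCC#CC(=O)OCc1ccccc1 | intermediate
5 | acetyl chloride | CC(=O)Cl | starting material
6 | 1,1-dichloroethene | C=C(Cl)Cl | starting material
7 | 4,4,4-trichlorobutan-2-one | CC(=O)CC(Cl)(Cl)Cl | intermediate (not isolated)
8 | 4,4-dichlorobut-3-en-2-one | CC(=O)C=C(Cl)Cl | intermediate
9 | 4,4-dimethoxybut-3-en-2-one | CC(=O)C=C(OC)OC | intermediate
10 | lithium 4,4-dimethoxybuta-1,3-dien-2-olate | [Li]OC(=C)C=C(OC)OC | intermediate (not isolated)
11 | 1,1-dimethoxy-3-(trimethylsilyloxy)buta-1,3-diene | COC(OC)=CC(=C)O[Si](C)(C)C | intermediate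
12 | benzyl 2-heptyl-6,6-dimethoxy-4-(trimethylsilyloxy)cyclohexa-1,4-diene-1-carboxylate | CCCCCCCC1=C(C(=O)OCc2ccccc2)C(OC)(OC)C=C(O[Si](C)(C)C)C1 | intermediate (not isolated)
13 | benzyl 2-heptyl-6-methoxy-4-(trimethylsilyloxy)benzoate | CCCCCCCc1cc(O[Si](C)(C)C)cc(OC)c1C(=O)OCc1ccccc1 | intermediate (not isolated)
14 | benzyl 2-heptyl-4-hydroxy-6-methoxybenzoate | CCCCCCCc1cc(O)cc(OC)c1C(=O)OCc1ccccc1 | intermediate
15 | orsellinic acid (2,4-dihydroxy-6-methylbenzoic acid) | Cc1cc(O)cc(O)c1C(=O)O | starting material
16 | benzyl 2,4-bis(benzyloxy)-6-methylbenzoate | Cc1cc(OCc2ccccc2)cc(OCc2ccccc2)c1C(=O)OCc1ccccc1 | intermediate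
17 | 2,4-bis(benzyloxy)-6-methylbenzoic acid | Cc1cc(OCc2ccccc2)cc(OCc2ccccc2)c1C(=O)O | intermediate
18 | 2,4-bis(benzyloxy)-6-methylbenzoyl chloride | Cc1cc(OCc2ccccc2)cc(OCc2ccccc2)c1C(=O)Cl | intermediate (not isolated)
19 | benzyl 4-{[2,4-bis(benzyloxy)-6-methylbenzoyl]oxy}-2-heptyl-6-methoxybenzoate | CCCCCCCc1cc(OC(=O)c2c(C)cc(OCc3ccccc3)cc2OCc2ccccc2)cc(OC)c1C(=O)OCc1ccccc1 | intermediate
20 | benzyl 4-[(2,4-dihydroxy-6-methylbenzoyl)oxy]-2-heptyl-6-hydroxybenzoate | CCCCCCCc1cc(OC(=O)c2c(C)cc(O)cc2O)cc(O)c1C(=O)OCc1ccccc1 | intermediate
21 | 4-[(2,4-dihydroxy-6-methylbenzoyl)oxy]-2-heptyl-6-hydroxybenzoic acid | CCCCCCCc1cc(OC(=O)c2c(C)cc(O)cc2O)cc(O)c1C(=O)O | target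

## Step count and risks

Total step count: 10. Longest linear sequence: 7 (steps 2, 3, 4, 5, 8, 9, 10).

**Step 5 (key step).** The ynoate has an alkyl group on its β-carbon and is a modest dienophile, so thermal decomposition or adventitious hydrolysis of the diene may outrun the cycloaddition. A second danger is hydrolysis of the ketal of the adduct before methanol is lost, which would remove the distinction between O4 and O6. The fallback drops the cycloaddition and builds ring A by a Michael–Claisen sequence followed by dehydrogenation. It sets out from 17 (kept as the ring B acid; 4 and 11 are not used) and comes back at 21. Dibenzyl malonate and (E)-undec-3-en-2-one, both purchased, with NaH in THF would give benzyl 6-heptyl-2,4-dioxocyclohexane-1-carboxylate F1 by conjugate addition and Claisen ring closure. Br2 in DMF would aromatise it to benzyl 2-heptyl-4,6-dihydroxybenzoate F2. Acylation with 18 (made from 17 as in step 8) should go to the C4 hydroxyl, because the C6 hydroxyl is held in a hydrogen bond to the ester, and give benzyl 4-{[2,4-bis(benzyloxy)-6-methylbenzoyl]oxy}-2-heptyl-6-hydroxybenzoate F3. H2 over 10% Pd/C then removes all three benzyl groups and gives 21.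

**Step 9.** Benzyl cations released by BCl3 may alkylate the phenolic rings if trapping is incomplete. The ring A ester is twisted by its two ortho substituents, so chelation-assisted demethylation may be slow and call for temperatures at which the depside ester suffers cleavage or acyl transfer. The fallback reverses the order of unmasking so that no benzyl cation is formed in the Lewis acid step. It sets out from 19 and comes back at 21. H2 over 10% Pd/C in EtOAc would remove the three benzyl groups and give 4-[(2,4-dihydroxy-6-methylbenzoyl)oxy]-2-heptyl-6-methoxybenzoic acid F4. BCl3 in CH2Cl2 at −78 °C → 0 °C would then bind the carboxyl group, chelate the neighbouring methoxy oxygen and remove the methyl group to give 21.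

**Step 8.** Addition to the carbonyl of an aroyl chloride with two ortho substituents is slow, and the acid chloride may meanwhile be lost through hydrolysis or ionisation. The fallback replaces the acid chloride by a mixed anhydride that reacts through an acylium-like species, for which ortho substituents are no obstacle. It sets out from 17 and 14 and comes back at 19. Trifluoroacetic anhydride in toluene at rt would convert 17 into 2,4-bis(benzyloxy)-6-methylbenzoic trifluoroacetic anhydride F5, which acylates the phenol of 14 in the same flask to give 19.

**Step 4.** The diene may be lost by hydrolysis or polymerisation during isolation, because the trimethylsilyl enol ether is very labile. The fallback uses a sturdier silyl group and soft enolisation in place of the lithium enolate. It sets out from 9 and comes back at 14. t-BuMe2SiOTf and Et3N in Et2O at 0 °C would give 3-(tert-butyldimethylsilyloxy)-1,1-dimethoxybuta-1,3-diene F6. Heating F6 with 4 as in step 5 would give benzyl 4-(tert-butyldimethylsilyloxy)-2-heptyl-6-methoxybenzoate F7 after loss of methanol. Bu4NF with AcOH in THF at 0 °C would cleave the silyl ether to 14.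

## Further compounds

F1 | step 5 | benzyl 6-heptyl-2,4-dioxocyclohexane-1-carboxylate (mixture of stereoisomers and enol forms) | CCCCCCCC1CC(=O)CC(=O)C1C(=O)OCc1ccccc1
F2 | step 5 | benzyl 2-heptyl-4,6-dihydroxybenzoate | CCCCCCCc1cc(O)cc(O)c1C(=O)OCc1ccccc1
F3 | step 5 | benzyl 4-{[2,4-bis(benzyloxy)-6-methylbenzoyl]oxy}-2-heptyl-6-hydroxybenzoate | CCCCCCCc1cc(OC(=O)c2c(C)cc(OCc3ccccc3)cc2OCc2ccccc2)cc(O)c1C(=O)OCc1ccccc1
F4 | step 9 | 4-[(2,4-dihydroxy-6-methylbenzoyl)oxy]-2-heptyl-6-methoxybenzoic acid | CCCCCCCc1cc(OC(=O)c2c(C)cc(O)cc2O)cc(OC)c1C(=O)O
F5 | step 8 | 2,4-bis(benzyloxy)-6-methylbenzoic trifluoroacetic anhydride | Cc1cc(OCc2ccccc2)cc(OCc2ccccc2)c1C(=O)OC(=O)C(F)(F)F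
F6 | step 4 | 3-(tert-butyldimethylsilyloxy)-1,1-dimethoxybuta-1,3-diene | COC(OC)=CC(=C)O[Si](C)(C)C(C)(C)C
F7 | step 4 | benzyl 4-(tert-butyldimethylsilyloxy)-2-heptyl-6-methoxybenzoate | CCCCCCCc1cc(O[Si](C)(C)C(C)(C)C)cc(OC)c1C(=O)OCc1ccccc1
A1 | alternative 1 | benzyl 4-{[2,4-bis(benzyloxy)-6-methylbenzoyl]oxy}-2-heptyl-6-hydroxybenzoate | CCCCCCCc1cc(OC(=O)c2c(C)cc(OCc3ccccc3)cc2OCc2ccccc2)cc(O)c1C(=O)OCc1ccccc1
A2 | alternative 1 | 1,5-bis(benzyloxy)-2-iodo-3-methylbenzene | Cc1cc(OCc2ccccc2)cc(OCc2ccccc2)c1I
A3 | alternative 1 | benzyl 2-heptyl-4,6-dihydroxybenzoate | CCCCCCCc1cc(O)cc(O)c1C(=O)OCc1ccccc1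
A4 | alternative 1 | carbon monoxide | [C-]#[O+]
A5 | alternative 2 | 2-heptyl-4,6-dihydroxybenzoic acid | CCCCCCCc1cc(O)cc(O)c1C(=O)O
A6 | alternative 2 | 3,5,7-trioxotetradecanoic acid | CCCCCCCC(=O)CC(=O)CC(=O)CC(=O)O
A7 | alternative 2 | 4-hydroxy-6-(2-oxononyl)-2H-pyran-2-one | CCCCCCCC(=O)CC1=CC(O)=CC(=O)O1
A8 | alternative 3 | benzyl 6-ethoxy-2-heptyl-4-hydroxybenzoate | CCCCCCCc1cc(O)cc(OCC)c1C(=O)OCc1ccccc1
A9 | alternative 3 | benzyl 2-diazo-4-methylidene-3-oxoundecanoate | CCCCCCCC(=C)C(=O)C(=[N+]=[N-])C(=O)OCc1ccccc1
A10 | alternative 3 | ethoxyethyne | CCOC#C
A11 | alternative 3 | benzyl 3-methylidene-2-(oxomethylidene)decanoate | CCCCCCCC(=C)C(C(=O)OCc1ccccc1)=C=O
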